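(Readings and results are simulated with made-up constants; scatter was added.)

A small charge of partner, 0.11 M, went into cedar against 0.10 M of starting material, with capture agent beside them. I had to say what cedar held at 12 h and which option was worth 6.0 h more.

| flask | starting material | partner | capture agent | temperature | remark | time |
|---|---|---|---|---|---|---|
| cedar | 0.10 M | 0.11 M | 0.030 M | −20 °C | the very flask that is asked about, followed so far |  |
| elm | 0.10 M | 0.22 M | 0.030 M | −25 °C | run made earlier |  |
| flask | 0.10 M | 0.110 M | 0.0300 M | −20 °C |  | 12 h |

- cedar (time / min: target / %): 90.0: 16.4; 240: 16.3; 480: 16.2; 720: 16.5
- elm (time / min: target / %): 4.00: 0.2; 10.0: 2.3; 20.0: 4.3; 30.0: 6.1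

(each reading ± 0.5 percentage points)

- blue: at 12 h add partner, 100% of the amount charged, then wait 6.0 h
- grey: at 12 h raise the temperature by 20 K, then wait 6.0 h
- green: change nothing and wait 6.0 h more
- violet: at 12 h take out 90% of the target then present, then wait 6.0 h

- target, in percent of the starting material first charged, at 12 h
- the option that brings most further target ("none" if no option brings more than 2 percentage points) (blue / grey / green / violet / none)
- target present, with what was taken out counted in, in percent of the starting material first charged, after blue
- target present, with what was taken out counted in, in percent of the starting material first charged, after grey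

- what is taken out of target is counted as made
- additions bring no volume worth counting

I read the runs as a ladder of times. On the shortest rung, elm's pace between its second and fourth readings reaches cedar's first flat reading, 16.4%, in 86.3 min. Cedar was already flat at 90.0 min, and it ran warmer than elm. On the next rung, the same pace needs 526 min for the whole charge of starting material, which is longer than the first rung. So target in cedar stopped well before elm's pace could have turned the whole charge of starting material into target. On the longest rung, cedar stayed level to 720 min, within the scatter of 0.5 percentage points.

I therefore took partner as the limiting reagent, though these readings cannot exclude an equilibrium. Cedar's first flat reading gives 6.71 as the partner cost, the partner charged for each target made. I froze that cost. By my own reckoning, blue's dose then buys as much again and reaches 32.8%, while grey, green and violet add no partner, so grey stays at 16.4%.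

The forecast gave 16.4% at 12 h, chose blue, and put blue at 28.5% and grey at 8%, saying: “I read this as equilibrium rather than exhaustion”. My figures stood higher for blue and for grey.

The flask gave 16.4%, and blue was best. Blue reached 45.9% and grey 16.4%, while violet brought 0 points.

    starting material → open intermediate (k = 1.10 × 10⁻⁴ s⁻¹, Ea = 89.0 kJ mol⁻¹)
    partner + open intermediate → target (k = 0.100 M⁻¹ s⁻¹, Ea = 38.0 kJ mol⁻¹)
    2 partner → homo product (k = 0.0230 M⁻¹ s⁻¹, Ea = 56.0 kJ mol⁻¹)
    open intermediate + capture agent → trapped intermediate (k = 0.00120 M⁻¹ s⁻¹, Ea = 64.0 kJ mol⁻¹)
    starting material + open intermediate → side product (k = 9.90 × 10⁻⁴ M⁻¹ s⁻¹, Ea = 49.0 kJ mol⁻¹)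
    (constants at −20 °C)

At 720 min, cedar held partner at 0% of its own charge and open intermediate at 29.4% of the starting material charged. Blue's dose had a partner cost of 3.72, lower than cedar's first, and my frozen figure of 32.8% stood below the 45.9% reached. A neighbouring flask kept cedar's partner charge but held 0.40 M of starting material. The frozen cost gave that neighbour 4.10% of its own charge of starting material. At 720 min that neighbour held 7.35% of target, a partner cost of 3.74, also lower than cedar's first, with homo product at 0.0403 M.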